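**Plan**
- Cuts: (a) the C–prenyl bond at the quaternary ring carbon C(CH3)(prenyl), made last by dearomative prenylation of a fully substituted acylphloroglucinol; (b) the bond between the exocyclic CH2 and the six-membered ring, made by reductive alkylation of the arene with a cyclopentanecarbaldehyde; (c) the aryl–acyl bond; (d) in the cyclopentane, the bond between the carbinol carbon C(OH)(CH3) and the neighbouring ring CH that carries the CH2 arm.
- Enabling feature: on the cyclopentane the carbinol oxygen and the exocyclic carbon on the adjacent ring CH are cis and 1,3-related, which is an aldol retron. At the acid oxidation level the two close to a cis-fused 2-oxetanone (6-oxabicyclo[3.2.0]heptan-7-one), a temporary ring that forces this cis pair while the five-membered ring forms. The third substituted ring carbon, CH(isopropenyl), is the only stereocentre of the open-chain precursor and steers the closure.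
- Forward: (S)-carvone is cleaved to (3S)-6-oxo-3-isopropenylheptanoic acid; aldol-lactonisation closes the cyclopentane, the only carbocycle built (the six-membered ring is bought as 2-methylphloroglucinol); the lactone is reduced away to the β-hydroxy aldehyde, which is joined to the acylated arene; prenylation dearomatises at the end.
- Stereochemistry: CH(isopropenyl) from (S)-carvone; the carbinol and CH(CH2) centres from the key step (cis through the lactone, trans to isopropenyl by substrate control); the acyl centre from (R)-2-methylbutanoic acid; the quaternary centre from a chiral palladium catalyst.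

Key step: step 3

Assumption: the acyl stereocentre of the target is R as drawn, so (R)-2-methylbutanoic acid is used; it and (S)-(+)-carvone are taken as purchasable in high enantiomeric purity. The target is written as one of its interconverting enol tautomers.

**Step 1**
Reactants: 1 (S)-(+)-carvone
Product: 3 (5S)-2-hydroxy-2-methyl-5-(prop-1-en-2-yl)cyclohexan-1-one (both C2 epimers), via hydroperoxide 2 (not isolated)
Conditions: Mn(dpm)3 (cat.), PhSiH3, O2 (1 atm), iPrOH, 0 °C; then P(OEt)3
Reagents that add atoms: dioxygen, O=O
Why: Mukaiyama-type reductive α-hydroxylation, in which a manganese hydride transfers a hydrogen atom to the enone β-carbon, the α-keto radical is trapped by O2 and the hydroperoxide is reduced by the phosphite; the conjugated alkene should react in preference to the isopropenyl group, and the new carbinol centre is destroyed in step 2, so its configuration does not matter.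

**Step 2**
Reactants: 3 (5S)-2-hydroxy-2-methyl-5-(prop-1-en-2-yl)cyclohexan-1-one
Product: 4 (3S)-6-oxo-3-(prop-1-en-2-yl)heptanoic acid
Conditions: H5IO6, THF/H2O, 0 °C to rt
Reagents that add atoms: water, O
Why: periodate cleavage of the α-hydroxy ketone through its hydrate cuts the C1–C2 bond to give the carboxylic acid and the methyl ketone, leaving the isopropenyl group and the stereocentre untouched.

**Step 3**
Reactants: 4 (3S)-6-oxo-3-(prop-1-en-2-yl)heptanoic acid
Product: 7 (1R,2S,5S)-5-methyl-2-(prop-1-en-2-yl)-6-oxabicyclo[3.2.0]heptan-7-one, via mixed tosyl anhydride 5 (not isolated), via acylpyridinium aldolate 6 (not isolated)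
Conditions: TsCl, 4-pyrrolidinopyridine, iPr2NEt, CH2Cl2, rt, slow addition of 4
Reagents that add atoms: none
Why: Tosyl chloride converts the acid into mixed anhydride 5, 4-pyrrolidinopyridine forms the N-acylpyridinium salt and the amine base deprotonates it to a pyridinium enolate, which adds to the methyl ketone to give aldolate 6, whose alkoxide then attacks the acylpyridinium carbon and releases the catalyst and the lactone. The closest known reaction type is the nucleophile-catalysed aldol-lactonisation of keto acids to bicyclic β-lactones, known for 6-oxo acids that carry a substituent at C3. The cyclopentane closes by a 5-(enolexo)-exo-trig aldol addition and the temporary 2-oxetanone by a 4-exo-trig acyl substitution. The carbinol centre and the α-centre are tied together by the four-membered ring, which can only be cis-fused, so the oxygen and the carboxyl carbon end up on the same face of the cyclopentane, as the hydroxyl and the CH2 arm must be in 17. The configuration of this pair relative to the carvone-derived centre is controlled by that centre: in the chair-like transition state the isopropenyl group should lie pseudo-equatorial and end up on the convex face, trans to the lactone carbonyl. The step needs enolisation at the carboxyl α-carbon and not at the ketone, and ring closure in preference to intermolecular acylation; the much higher acidity of the acylpyridinium α-hydrogens and the 1,5-relationship of enolate and ketone, helped by slow addition, should secure both.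

**Step 4**
Reactants: 7 (1R,2S,5S)-5-methyl-2-(prop-1-en-2-yl)-6-oxabicyclo[3.2.0]heptan-7-one
Product: 8 (1S,2S,3S)-2-(hydroxymethyl)-1-methyl-3-(prop-1-en-2-yl)cyclopentan-1-ol
Conditions: LiAlH4, THF, 0 °C
Reagents that add atoms: none
Why: hydride reduction of the strained β-lactone with acyl C–O cleavage removes the temporary ring and should give the 1,3-diol without touching the three stereocentres or the alkene.

**Step 5**
Reactants: 8 (1S,2S,3S)-2-(hydroxymethyl)-1-methyl-3-(prop-1-en-2-yl)cyclopentan-1-ol
Product: 9 (1R,2S,5S)-2-hydroxy-2-methyl-5-(prop-1-en-2-yl)cyclopentane-1-carbaldehyde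
Conditions: TEMPO (cat.), PhI(OAc)2, CH2Cl2, rt; used crude
Reagents that add atoms: none
Why: oxoammonium oxidation is selective for the primary alcohol (the tertiary one cannot be oxidised), and the mild, non-basic conditions should avoid retro-aldol opening, dehydration and epimerisation of the aldol product.

**Step 6**
Reactants: 10 (R)-2-methylbutanoic acid, 11 2-methylbenzene-1,3,5-triol
Product: 13 (2R)-2-methyl-1-(2,4,6-trihydroxy-3-methylphenyl)butan-1-one, via acid chloride 12 (not isolated)
Conditions: (COCl)2, DMF (cat.), CH2Cl2, 0 °C to rt; then 11, AlCl3, PhNO2, 0 °C to rt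
Reagents that add atoms: none
Why: Friedel–Crafts C-acylation with the acid chloride made in situ; the two free ring positions of 11 are equivalent, the product ketone is deactivated toward a second acylation, and the stereocentre comes unchanged from 10 provided the temperature is kept low to limit enolisation of the acylium and ketone–AlCl3 complexes.

**Step 7**
Reactants: 13 (2R)-2-methyl-1-(2,4,6-trihydroxy-3-methylphenyl)butan-1-one, 9 (1R,2S,5S)-2-hydroxy-2-methyl-5-(prop-1-en-2-yl)cyclopentane-1-carbaldehyde
Product: 15 (2R)-1-(2,4,6-trihydroxy-3-{[(1R,2S,5S)-2-hydroxy-2-methyl-5-(prop-1-en-2-yl)cyclopentyl]methyl}-5-methylphenyl)-2-methylbutan-1-one, via ortho-quinone methide 14 (not isolated)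
Conditions: Hantzsch ester, L-proline (20 mol%), CH2Cl2, rt
Reagents that add atoms: none
Why: organocatalytic three-component reductive alkylation, in which proline-mediated Knoevenagel-type condensation at the single free nuclear carbon of 13 gives ortho-quinone methide 14, which is reduced at once by hydride transfer from the Hantzsch ester with rearomatisation; no stereocentre is formed, and the α-centre of 9, should it enolise, is expected to return to the more stable arrangement (trans to isopropenyl, cis to the hydroxyl).

**Step 8**
Reactants: 15 (2R)-1-(2,4,6-trihydroxy-3-{[(1R,2S,5S)-2-hydroxy-2-methyl-5-(prop-1-en-2-yl)cyclopentyl]methyl}-5-methylphenyl)-2-methylbutan-1-one, 16 prenyl acetate (3-methylbut-2-en-1-yl acetate)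
Product: 17 (6R)-3,5-dihydroxy-4-{[(1R,2S,5S)-2-hydroxy-2-methyl-5-(prop-1-en-2-yl)cyclopentyl]methyl}-6-methyl-6-(3-methylbut-2-en-1-yl)-2-[(2R)-2-methylbutanoyl]cyclohexa-2,4-dien-1-one (CNP0299585.1)
Conditions: Pd2(dba)3·CHCl3 (2.5 mol%), trans-N,N'-(cyclohexane-1,2-diyl)bis[2-(diphenylphosphino)benzamide] (7.5 mol%, the enantiomer that gives the (6R) product), Et3N, CH2Cl2, 0 °C
Reagents that add atoms: none
Why: Proposed new method: Pd(0) ionises 16 to a cationic η3-(1,1-dimethylallyl)palladium complex held in the chiral pocket of the diamide–bisphosphine ligand, and the triethylammonium phenolate of 15 attacks its unsubstituted terminus through the ring carbon that carries the methyl group (the carbon bearing the CH2-cyclopentyl arm is shielded by that β-branched substituent, the acyl-bearing carbon is not nucleophilic, and O-prenyl ethers re-ionise under Pd(0) and funnel to carbon), so that dearomatisation creates the quaternary centre on the face chosen by the ligand and not by the four remote stereocentres; the closest known reaction types are the racemic Pd-catalysed dearomative allylation of acylphloroglucinols, the Pd-catalysed intermolecular asymmetric allylic dearomatisation of 1-substituted 2-naphthols and the linear-selective asymmetric Tsuji–Trost prenylation of 3-substituted oxindoles, and the ligand antipode that delivers the (6R) centre has to be found by experiment.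

**Compound list**
1 | (S)-(+)-carvone, (5S)-2-methyl-5-(prop-1-en-2-yl)cyclohex-2-en-1-one | CC1=CC[C@@H](CC1=O)C(C)=C | starting material
2 | (5S)-2-hydroperoxy-2-methyl-5-(prop-1-en-2-yl)cyclohexan-1-one (both C2 epimers) | CC1(OO)CC[C@@H](CC1=O)C(C)=C | intermediate
3 | (5S)-2-hydroxy-2-methyl-5-(prop-1-en-2-yl)cyclohexan-1-one (both C2 epimers) | CC1(O)CC[C@@H](CC1=O)C(C)=C | intermediate
4 | (3S)-6-oxo-3-(prop-1-en-2-yl)heptanoic acid | CC(=O)CC[C@@H](CC(=O)O)C(C)=C | intermediate
5 | (3S)-6-oxo-3-(prop-1-en-2-yl)heptanoic 4-methylbenzenesulfonic anhydride | CC(=O)CC[C@@H](CC(=O)OS(=O)(=O)c1ccc(C)cc1)C(C)=C | intermediate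
6 | 1-{[(1R,2S,5S)-2-methyl-2-oxido-5-(prop-1-en-2-yl)cyclopentyl]carbonyl}-4-(pyrrolidin-1-yl)pyridin-1-ium (zwitterion) | C=C(C)[C@H]1CC[C@](C)([O-])[C@@H]1C(=O)[n+]1ccc(cc1)N1CCCC1 | intermediate
7 | (1R,2S,5S)-5-methyl-2-(prop-1-en-2-yl)-6-oxabicyclo[3.2.0]heptan-7-one | C=C(C)[C@H]1CC[C@]2(C)OC(=O)[C@H]12 | intermediate
8 | (1S,2S,3S)-2-(hydroxymethyl)-1-methyl-3-(prop-1-en-2-yl)cyclopentan-1-ol | C=C(C)[C@H]1CC[C@](C)(O)[C@@H]1CO | intermediate
9 | (1R,2S,5S)-2-hydroxy-2-methyl-5-(prop-1-en-2-yl)cyclopentane-1-carbaldehyde | C=C(C)[C@H]1CC[C@](C)(O)[C@@H]1C=O | intermediate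
10 | (R)-2-methylbutanoic acid | CC[C@@H](C)C(=O)O | starting material
11 | 2-methylbenzene-1,3,5-triol (2-methylphloroglucinol) | Cc1c(O)cc(O)cc1O | starting material
12 | (R)-2-methylbutanoyl chloride | CC[C@@H](C)C(Cl)=O | intermediate
13 | (2R)-2-methyl-1-(2,4,6-trihydroxy-3-methylphenyl)butan-1-one | CC[C@@H](C)C(=O)c1c(O)cc(O)c(C)c1O | intermediate
14 | ortho-quinone methide from 13 and 9: 3,5-dihydroxy-6-{[(1R,2S,5S)-2-hydroxy-2-methyl-5-(prop-1-en-2-yl)cyclopentyl]methylidene}-2-methyl-4-[(2R)-2-methylbutanoyl]cyclohexa-2,4-dien-1-one | C=C(C)[C@H]1CC[C@](C)(O)[C@@H]1C=C1C(=O)C(C)=C(O)C(C(=O)[C@H](C)CC)=C1O | intermediate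
15 | (2R)-1-(2,4,6-trihydroxy-3-{[(1R,2S,5S)-2-hydroxy-2-methyl-5-(prop-1-en-2-yl)cyclopentyl]methyl}-5-methylphenyl)-2-methylbutan-1-one | C=C(C)[C@H]1CC[C@](C)(O)[C@@H]1Cc1c(O)c(C)c(O)c(C(=O)[C@H](C)CC)c1O | intermediate
16 | prenyl acetate (3-methylbut-2-en-1-yl acetate) | CC(C)=CCOC(C)=O | starting material
17 | (6R)-3,5-dihydroxy-4-{[(1R,2S,5S)-2-hydroxy-2-methyl-5-(prop-1-en-2-yl)cyclopentyl]methyl}-6-methyl-6-(3-methylbut-2-en-1-yl)-2-[(2R)-2-methylbutanoyl]cyclohexa-2,4-dien-1-one | C=C(C)[C@H]1CC[C@](C)(O)[C@@H]1CC1=C(O)[C@@](C)(CC=C(C)C)C(=O)C(C(=O)[C@H](C)CC)=C1O | target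

**Totals and risks**
Total step count: 8. Longest linear sequence: 7 steps (steps 1–5, 7 and 8, from carvone).

Steps most likely to fail:

Step 8 (Proposed new method). The phenolate may attack the π-prenyl complex with poor facial discrimination, or on oxygen, or at the tertiary allyl terminus, and the C-prenyl product may re-ionise under Pd(0) and erode the quaternary centre. The fallback sets out from 15 and gives up catalyst control: classical alkylative dearomatisation of the lupulone type with sodium methoxide and prenyl bromide in methanol at 0 °C should prenylate the methyl-bearing carbon without facial preference. This would give 17 together with its epimer at the quaternary carbon, (6S)-3,5-dihydroxy-4-{[(1R,2S,5S)-2-hydroxy-2-methyl-5-(prop-1-en-2-yl)cyclopentyl]methyl}-6-methyl-6-(3-methylbut-2-en-1-yl)-2-[(2R)-2-methylbutanoyl]cyclohexa-2,4-dien-1-one F1. The two are diastereomers because of the four fixed stereocentres and would be separated by preparative HPLC, so the fallback comes back to the route at 17.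

Step 7. Under amine catalysis the tertiary aldol 9 may lose water or open by retro-aldol reaction before it condenses, and ortho-quinone methide 14 may tautomerise to an ortho-hydroxystyrene (loss of the α-stereocentre) faster than it is reduced. The fallback sets out from lactone 7 and masks the tertiary alcohol before the aldehyde is ever freed. Aminolysis of 7 with MeNH(OMe)·HCl and AlMe3 should give (1R,2S,5S)-2-hydroxy-N-methoxy-N,2-dimethyl-5-(prop-1-en-2-yl)cyclopentane-1-carboxamide F2. Silylation with TESOTf and 2,6-lutidine gives (1R,2S,5S)-N-methoxy-N,2-dimethyl-5-(prop-1-en-2-yl)-2-[(triethylsilyl)oxy]cyclopentane-1-carboxamide F3. DIBAL-H at −78 °C gives (1R,2S,5S)-2-methyl-5-(prop-1-en-2-yl)-2-[(triethylsilyl)oxy]cyclopentane-1-carbaldehyde F4, which can no longer undergo retro-aldol cleavage. Reductive alkylation of 13 with F4 under the conditions of step 7 gives (2R)-1-[2,4,6-trihydroxy-3-methyl-5-({(1R,2S,5S)-2-methyl-5-(prop-1-en-2-yl)-2-[(triethylsilyl)oxy]cyclopentyl}methyl)phenyl]-2-methylbutan-1-one F5. HF·pyridine in THF at 0 °C removes the silyl group, and the fallback comes back to the route at 15.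

Step 3. The activated acid may acylate intermolecularly or oligomerise through a ketene, or the enolate may add through the other face and give the lactone with the ring-fusion pair cis to the isopropenyl group. The fallback sets out from 3 and closes the same ring bond by a reversible aldol addition at the aldehyde level. NaBH4 in methanol should give (4S)-1-methyl-4-(prop-1-en-2-yl)cyclohexane-1,2-diol F6, and NaIO4 in THF/water should cleave it to (3S)-6-oxo-3-(prop-1-en-2-yl)heptanal F7. Proline-catalysed 5-enolexo aldolisation at 0 °C, using the matched enantiomer of the catalyst and stopped before dehydration, should then deliver the aldol under thermodynamic control (formyl group trans to isopropenyl and hydrogen-bonded to the cis hydroxyl). The fallback comes back to the route at 9.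

**Further compounds**
F1 | step 8 | (6S)-3,5-dihydroxy-4-{[(1R,2S,5S)-2-hydroxy-2-methyl-5-(prop-1-en-2-yl)cyclopentyl]methyl}-6-methyl-6-(3-methylbut-2-en-1-yl)-2-[(2R)-2-methylbutanoyl]cyclohexa-2,4-dien-1-one | C=C(C)[C@H]1CC[C@](C)(O)[C@@H]1CC1=C(O)[C@](C)(CC=C(C)C)C(=O)C(C(=O)[C@H](C)CC)=C1O
F2 | step 7 | (1R,2S,5S)-2-hydroxy-N-methoxy-N,2-dimethyl-5-(prop-1-en-2-yl)cyclopentane-1-carboxamide | C=C(C)[C@H]1CC[C@](C)(O)[C@@H]1C(=O)N(C)OC
F3 | step 7 | (1R,2S,5S)-N-methoxy-N,2-dimethyl-5-(prop-1-en-2-yl)-2-[(triethylsilyl)oxy]cyclopentane-1-carboxamide | C=C(C)[C@H]1CC[C@](C)(O[Si](CC)(CC)CC)[C@@H]1C(=O)N(C)OC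
F4 | step 7 | (1R,2S,5S)-2-methyl-5-(prop-1-en-2-yl)-2-[(triethylsilyl)oxy]cyclopentane-1-carbaldehyde | C=C(C)[C@H]1CC[C@](C)(O[Si](CC)(CC)CC)[C@@H]1C=O
F5 | step 7 | (2R)-1-[2,4,6-trihydroxy-3-methyl-5-({(1R,2S,5S)-2-methyl-5-(prop-1-en-2-yl)-2-[(triethylsilyl)oxy]cyclopentyl}methyl)phenyl]-2-methylbutan-1-one | C=C(C)[C@H]1CC[C@](C)(O[Si](CC)(CC)CC)[C@@H]1Cc1c(O)c(C)c(O)c(C(=O)[C@H](C)CC)c1O
F6 | step 3 | (4S)-1-methyl-4-(prop-1-en-2-yl)cyclohexane-1,2-diol (mixture of diastereomers) | CC1(O)CC[C@@H](CC1O)C(C)=C
F7 | step 3 | (3S)-6-oxo-3-(prop-1-en-2-yl)heptanal | CC(=O)CC[C@@H](CC=O)C(C)=C
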